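**Retrosynthetic overview**

- The last bond is the C4–O ether of the 5-hydroxy half. It is made by adding (2S,4R)-5,6,7-trimethoxyflavan-4-ol to the o-quinone methide of the 5-hydroxy half; axial attack gives the 2,4-trans ether.
- Both partners come from one C2-symmetric bis(5,6,7-trimethoxyflavan-4-yl) ether. DDQ/H2O turns one half into the flavanone (needed for chelation-directed 5-O-demethylation, then reduction) and releases the other half as the trans-alcohol.
- That ether is made in one operation from two molecules of (S)-3-phenyl-3-(3,4,5-trimethoxyphenoxy)propanal: two Friedel–Crafts ring closures plus dehydrative etherification.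
- The aldehyde comes from 3,4,5-trimethoxyphenol and (R)-1-phenylbut-3-en-1-ol by Mitsunobu inversion (sets both C2 centers) and ozonolysis.
- Ring order: the aromatic rings are bought; the two pyran rings (ring C of each half) form together in step 3; no ring is formed afterwards.

Assumption: (R)-1-phenylbut-3-en-1-ol is bought as the single enantiomer (≥98% ee); flavonoid numbering (O1, C2, C3, C4, C4a, C5–C8, C8a) is used throughout.

**Route**

Step 1
Reactants: 1 3,4,5-trimethoxyphenol; 2 (R)-1-phenylbut-3-en-1-ol
Product: 3 (S)-1,2,3-trimethoxy-5-[(1-phenylbut-3-en-1-yl)oxy]benzene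
Conditions: PPh3, DIAD, THF, 0 °C → rt
Reagents that add atoms: none
Why: Mitsunobu etherification displaces the oxyphosphonium by phenoxide in an SN2 step, so the (R)-carbinol is inverted to the (S)-benzylic aryl ether that becomes C2 of both flavan halves.

Step 2
Reactants: 3 (S)-1,2,3-trimethoxy-5-[(1-phenylbut-3-en-1-yl)oxy]benzene
Product: 4 (S)-3-phenyl-3-(3,4,5-trimethoxyphenoxy)propanal
Conditions: O3 (1.0 equiv), CH2Cl2, −78 °C; then PPh3, −78 °C → rt
Reagents that add atoms: ozone, [O-][O+]=O
Why: Ozonolysis with reductive work-up cleaves the terminal alkene (much more reactive than the arene at −78 °C) under neutral conditions, which avoids β-elimination of the aryloxy group and leaves the stereocenter untouched.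

Step 3
Reactants: 4 (S)-3-phenyl-3-(3,4,5-trimethoxyphenoxy)propanal (two molecules)
Product: 6 bis[(2S,4R)-5,6,7-trimethoxy-2-phenylchroman-4-yl] ether, via cis-flavan-4-ol 5 (not isolated)
Conditions: camphor-10-sulfonic acid (10 mol%), 4 Å molecular sieves (zeolite Na12[(AlO2)12(SiO2)12]), CH2Cl2 (0.3 M), −20 → 0 °C; Et3N quench
Reagents that add atoms: none
Why: Proposed new method: the protonated aldehyde closes a six-membered ring by intramolecular Friedel–Crafts hydroxyalkylation at the position ortho to the ether oxygen (activated by three alkoxy groups, both ortho positions equivalent) through a chair-like transition state in which the 2-phenyl and the developing C4–OH (hydrogen-bonded to the peri 5-methoxy oxygen) are both equatorial, so the first-formed alcohol is mainly the 2,4-cis flavan-4-ol 5; 5 (like any trans epimer formed beside it) ionizes to a C4 cation stabilized by O1 and the 5- and 7-methoxy groups, a second alcohol molecule captures it on oxygen, and because both C4–O bonds of the ether ionize reversibly while water is sequestered, the ether settles in the bis-2,4-trans (4R,4R) arrangement, each bulky 4-alkoxy group pseudo-axial, away from the peri 5-methoxy group and anti to the equatorial 2-phenyl; the closest known reaction types are the acid-mediated cyclization of 3-aryloxypropanals to chroman-4-ols and the dehydrative self-etherification of electron-rich benzylic alcohols.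

Step 4
Reactants: 6 bis[(2S,4R)-5,6,7-trimethoxy-2-phenylchroman-4-yl] ether
Product: 7 (S)-5,6,7-trimethoxy-2-phenylchroman-4-one and 8 (2S,4R)-5,6,7-trimethoxy-2-phenylchroman-4-ol (both isolated)
Conditions: DDQ (1.0 equiv), CH2Cl2/aq. NaH2PO4–Na2HPO4 buffer (pH 7) 10:1, 0 °C → rt
Reagents that add atoms: water, O
Why: This is the oxidative cleavage of an electron-rich benzylic ether (as in removal of p-methoxybenzyl ethers): DDQ takes hydride from C4–H of one half, water collapses the oxocarbenium ion to ketone 7 and releases the other half as the trans-alcohol 8 with its C4–O bond and (2S,4R) centers intact, the buffer keeps the acidic hydroquinone from ionizing 8, and one equivalent of oxidant limits the change to one half.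

Step 5
Reactants: 7 (S)-5,6,7-trimethoxy-2-phenylchroman-4-one
Product: 9 (S)-5-hydroxy-6,7-dimethoxy-2-phenylchroman-4-one
Conditions: BCl3 (1.5 equiv), CH2Cl2, −78 → −20 °C; then H2O
Reagents that add atoms: none
Why: In this chelation-directed demethylation, boron bridges the C4 carbonyl and the peri 5-methoxy oxygen and chloride removes only that methyl group; C2 is not involved, and low temperature guards against Lewis-acid ring opening.

Step 6
Reactants: 9 (S)-5-hydroxy-6,7-dimethoxy-2-phenylchroman-4-one
Product: 10 (2S,4S)-6,7-dimethoxy-2-phenylchromane-4,5-diol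
Conditions: NaBH4, THF/MeOH, 0 °C; then aq. NaH2PO4–Na2HPO4 buffer (pH 7)
Reagents that add atoms: none
Why: Borohydride reduction of the ketone by axial hydride delivery gives mainly the 2,4-cis diol; the C4 configuration does not matter because C4 becomes planar in step 7, and the product is used at once.

Step 7
Reactants: 10 (2S,4S)-6,7-dimethoxy-2-phenylchromane-4,5-diol; 8 (2S,4R)-5,6,7-trimethoxy-2-phenylchroman-4-ol (1.5 equiv)
Product: 12 beilschmieflavonoid B, via o-quinone methide 11 (not isolated)
Conditions: 4 Å molecular sieves (zeolite Na12[(AlO2)12(SiO2)12]), toluene, 80 °C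
Reagents that add atoms: none
Why: Thermal dehydration of the ortho-hydroxybenzylic alcohol gives o-quinone methide 11, and oxa-Michael (1,4-) addition of alcohol 8 at C4 from the axial face anti to the 2-phenyl restores aromaticity and sets the 2,4-trans (4R) center; the centers of 8 are untouched, and excess 8 with water removal suppresses self-etherification of 10.

**Compound list**

1 | 3,4,5-trimethoxyphenol | COc1cc(O)cc(OC)c1OC | starting material
2 | (R)-1-phenylbut-3-en-1-ol | O[C@H](CC=C)c1ccccc1 | starting material
3 | (S)-1,2,3-trimethoxy-5-[(1-phenylbut-3-en-1-yl)oxy]benzene | COc1cc(O[C@@H](CC=C)c2ccccc2)cc(OC)c1OC | intermediate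
4 | (S)-3-phenyl-3-(3,4,5-trimethoxyphenoxy)propanal | COc1cc(O[C@@H](CC=O)c2ccccc2)cc(OC)c1OC | intermediate
5 | (2S,4S)-5,6,7-trimethoxy-2-phenylchroman-4-ol (2,4-cis; formed and consumed in step 3) | O[C@H]1C[C@@H](c2ccccc2)Oc2cc(OC)c(OC)c(OC)c21 | intermediate
6 | bis[(2S,4R)-5,6,7-trimethoxy-2-phenylchroman-4-yl] ether | COc1cc2c(c(OC)c1OC)[C@H](O[C@@H]1C[C@@H](c3ccccc3)Oc3cc(OC)c(OC)c(OC)c31)C[C@@H](c1ccccc1)O2 | intermediate
7 | (S)-5,6,7-trimethoxy-2-phenylchroman-4-one | O=C1C[C@@H](c2ccccc2)Oc2cc(OC)c(OC)c(OC)c21 | intermediate
8 | (2S,4R)-5,6,7-trimethoxy-2-phenylchroman-4-ol (2,4-trans) | O[C@@H]1C[C@@H](c2ccccc2)Oc2cc(OC)c(OC)c(OC)c21 | intermediate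
9 | (S)-5-hydroxy-6,7-dimethoxy-2-phenylchroman-4-one | O=C1C[C@@H](c2ccccc2)Oc2cc(OC)c(OC)c(O)c21 | intermediate
10 | (2S,4S)-6,7-dimethoxy-2-phenylchromane-4,5-diol (2,4-cis) | O[C@H]1C[C@@H](c2ccccc2)Oc2cc(OC)c(OC)c(O)c21 | intermediate
11 | (S)-6,7-dimethoxy-2-phenyl-2,3-dihydro-5H-chromen-5-one (o-quinone methide, C4=C4a) | O=C1C(OC)=C(OC)C=C2O[C@H](c3ccccc3)CC=C12 | intermediate
12 | beilschmieflavonoid B, (2S,4R)-6,7-dimethoxy-2-phenyl-4-{[(2S,4R)-5,6,7-trimethoxy-2-phenylchroman-4-yl]oxy}chroman-5-ol | COc1cc2c(c(O)c1OC)[C@H](O[C@@H]1C[C@@H](c3ccccc3)Oc3cc(OC)c(OC)c(OC)c31)C[C@@H](c1ccccc1)O2 | target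

**Step count and risks**

Total steps: 7. Longest linear sequence: 7 steps (steps 1 to 7; alcohol 8 isolated in step 4 re-enters in step 7).

Step 3 is the most likely to fail. The C4 cation can also be captured irreversibly at C8 of another molecule (C-linked oligomers) or lose a proton to the flav-3-ene, and the aldehyde can lose the phenol by β-elimination. The fallback sets out from 4 and comes back at 8 (and at 7 for the ketone branch). Et3SiH/CF3CO2H in CH2Cl2 at −20 °C runs the same ring closure but reduces the C4 cation at once, giving (S)-5,6,7-trimethoxy-2-phenylchromane F1. DDQ in CH2Cl2/aqueous pH 7 buffer then removes hydride from C4 and water enters from the axial face to give 8. Part of 8 is oxidized further by the same reagent to 7; the two are separated, and ether 6 is bypassed.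

Step 4 is the second risk. In the trans ether the C4–H bond is pseudo-equatorial and poorly aligned with the arene, so hydride abstraction may be slow, and released 8 can be over-oxidized. The fallback sets out from 6 and comes back at 7 and 8. Catalytic camphor-10-sulfonic acid in THF/H2O at 0 °C hydrolyzes 6 to the flavan-4-ol: 8 from axial capture of water, together with its C4 epimer 5. The epimers are separated, 8 goes on to step 7, and 5 (plus any surplus 8) is oxidized with Dess–Martin periodinane in CH2Cl2 to 7. This fallback needs no new compound (F0).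

Step 7 is the third risk. Diol 10 can etherify with itself, and the o-quinone methide can oligomerize or alkylate C8 of 8. The fallback sets out from 10 and comes back at 12. 1,1'-Carbonyldiimidazole in CH2Cl2 ties the 4- and 5-oxygens into (2S,4S)-6,7-dimethoxy-2-phenylchromane-4,5-diyl carbonate F2, which has no free 4-OH. Warming F2 with 8 in toluene expels CO2 and gives the same o-quinone methide 11 with 8 as the only alcohol present.

Further compounds
F1 | step 3 | (S)-5,6,7-trimethoxy-2-phenylchromane | COc1cc2c(c(OC)c1OC)CC[C@@H](c1ccccc1)O2
F0 | step 4 | none | none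
F2 | step 7 | (2S,4S)-6,7-dimethoxy-2-phenylchromane-4,5-diyl carbonate | O=C1O[C@H]2C[C@@H](c3ccccc3)Oc3cc(OC)c(OC)c(O1)c32
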